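**Retrosynthetic overview**

1. Locants: chain C1 (CH2OH) to C15 (alkyne carbon on ring carbon C1'), carbinol C4'. No ring is formed in the route: the cyclohexene ring and its (R)-carbinol are carried intact from (4R,6R)-actinol.
2. Target 24 ⇐ bis-TBS ether 23 ⇐ one-flask three-component union at the C11–C12 bond: ring-bound terminal buta-1,3-diyne 9 (C12–C15) + Me3Al (the methyl on C13) + all-E tetraenyl iodide 21 (C1–C11).
3. Enabling feature: the methyl-branched (E)-C12=C13 alkene between the C11–C12 single bond and the C14≡C15 alkyne is the retron of a syn-methylmetalation of a terminal diyne. C14≡C15 sits on tetrasubstituted C1', flanked by the gem-dimethyl carbon C6' and the methyl-bearing C2', so only the terminal alkyne should react.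
4. 9 ⇐ enol triflate 4 of TBS-actinol + zinc diynide from bis(TMS)butadiyne 5. 21 ⇐ hydrozirconation–iodination of trienyne 19 ⇐ the same methylalumination/Negishi union of pentynyl silyl ether 16 with iododienyne 15 ⇐ Takai olefination of the enynal from (E)-enynol 10.

Key step: step 11

Remark: compounds 1, 5, 10 (the isomer with ethynyl trans to CH2OH) and 16 are assumed to be purchasable; all polyene intermediates are to be handled under argon, cold and in dim light.

**Route**

Step 1
Reactants: 1 (4R,6R)-4-hydroxy-2,2,6-trimethylcyclohexan-1-one (actinol)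
Product: 2 (4R,6R)-4-{[tert-butyl(dimethyl)silyl]oxy}-2,2,6-trimethylcyclohexan-1-one
Conditions: TBSCl, imidazole, DMF, rt
Reagents that add atoms: tert-butyldimethylsilyl chloride, CC(C)(C)[Si](C)(C)Cl
Why: Imidazole-promoted O-silylation (silyl ether formation) of the secondary alcohol leaves both stereocentres untouched and masks the hydroxyl against the bases and organometallics that follow.

Step 2
Reactants: 2 (4R,6R)-4-{[tert-butyl(dimethyl)silyl]oxy}-2,2,6-trimethylcyclohexan-1-one
Product: 4 (4R)-4-{[tert-butyl(dimethyl)silyl]oxy}-2,6,6-trimethylcyclohex-1-en-1-yl trifluoromethanesulfonate, via lithium enolate 3 (not isolated)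
Conditions: LDA, THF, −78 °C; PhNTf2, −78 °C → rt
Reagents that add atoms: N-phenylbis(trifluoromethanesulfonimide), O=S(=O)(N(c1ccccc1)S(=O)(=O)C(F)(F)F)C(F)(F)F
Why: The ketone has a single α-hydrogen (C-6; the other α-carbon is quaternary), so deprotonation gives one enolate whose O-triflation (enol triflate formation) erases the C-6 centre by design while the C-4 (R) centre is not involved.

Step 3
Reactants: 4 (4R)-4-{[tert-butyl(dimethyl)silyl]oxy}-2,6,6-trimethylcyclohex-1-en-1-yl trifluoromethanesulfonate, 5 1,4-bis(trimethylsilyl)buta-1,3-diyne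
Product: 8 tert-butyl(dimethyl)({(1R)-3,5,5-trimethyl-4-[4-(trimethylsilyl)buta-1,3-diyn-1-yl]cyclohex-3-en-1-yl}oxy)silane, via lithium diynide 6 (not isolated), via diynylzinc chloride 7 (not isolated)
Conditions: 5, MeLi·LiBr, THF, 0 °C → rt; ZnCl2, 0 °C; then 4, Pd(PPh3)4 (cat.), THF, rt → 45 °C
Reagents that add atoms: none
Why: Mono-desilylation of 5 by MeLi·LiBr, transmetalation to zinc and Negishi alkynylation of the alkenyl triflate join the ring sp2 carbon to the diyne, the zinc diynide being reactive enough for the hindered tetrasubstituted triflate while the remaining C–Si bond keeps the diyne monofunctional.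

Step 4
Reactants: 8 tert-butyl(dimethyl)({(1R)-3,5,5-trimethyl-4-[4-(trimethylsilyl)buta-1,3-diyn-1-yl]cyclohex-3-en-1-yl}oxy)silane
Product: 9 {[(1R)-4-(buta-1,3-diyn-1-yl)-3,5,5-trimethylcyclohex-3-en-1-yl]oxy}(tert-butyl)dimethylsilane
Conditions: K2CO3 (cat.), MeOH–THF, 0 °C → rt; used at once as a solution
Reagents that add atoms: none
Why: Base-catalysed methanolysis of the alkynyl C–Si bond (protodesilylation) is selective over the secondary TBS ether and exposes the terminal alkyne needed for carbometalation.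

Step 5
Reactants: 10 (2E)-3-methylpent-2-en-4-yn-1-ol
Product: 13 (2E)-3-methyl-5-(trimethylsilyl)pent-2-en-4-yn-1-ol, via dilithio dianion 11 (not isolated), via C,O-bis(trimethylsilyl) ether 12 (not isolated)
Conditions: n-BuLi (2 equiv), THF, −78 → 0 °C; TMSCl (2 equiv), −78 °C → rt; then 1 M HCl (aq), rt
Reagents that add atoms: chlorotrimethylsilane, C[Si](C)(C)Cl
Why: Double deprotonation (alkoxide and acetylide), bis-silylation and mild acid hydrolysis of the labile O–SiMe3 bond give the C-silylated enynol (alkyne protection) without touching the E alkene.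

Step 6
Reactants: 13 (2E)-3-methyl-5-(trimethylsilyl)pent-2-en-4-yn-1-ol
Product: 14 (2E)-3-methyl-5-(trimethylsilyl)pent-2-en-4-ynal
Conditions: MnO2, CH2Cl2, rt
Reagents that add atoms: none
Why: MnO2 oxidation of the allylic alcohol stops at the aldehyde under neutral conditions, so the E geometry of the trisubstituted alkene should be kept.

Step 7
Reactants: 14 (2E)-3-methyl-5-(trimethylsilyl)pent-2-en-4-ynal
Product: 15 [(3E,5E)-6-iodo-3-methylhexa-3,5-dien-1-yn-1-yl]trimethylsilane
Conditions: CrCl2, CHI3, THF, 0 °C → rt, dark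
Reagents that add atoms: iodoform, IC(I)I
Why: Takai olefination converts the enal into the vinyl iodide with the E selectivity characteristic of the gem-dichromium reagent and tolerates the silylalkyne.

Step 8
Reactants: 15 [(3E,5E)-6-iodo-3-methylhexa-3,5-dien-1-yn-1-yl]trimethylsilane, 16 tert-butyl(dimethyl)(pent-4-yn-1-yloxy)silane
Product: 18 tert-butyl(dimethyl){[(4E,6E,8E)-4,9-dimethyl-11-(trimethylsilyl)undeca-4,6,8-trien-10-yn-1-yl]oxy}silane, via alkenylalane 17 (not isolated)
Conditions: 16, Me3Al, Cp2ZrCl2 (cat.), CH2Cl2, 0 °C → rt; volatiles off; then 15, ZnCl2 (cat.), Pd2(dba)3/P(2-furyl)3 (cat.), THF, rt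
Reagents that add atoms: trimethylaluminium, C[Al](C)C
Why: Zr-catalysed syn-methylalumination of the terminal alkyne puts methyl on the internal carbon and aluminium on the terminus (E-alane 17), and Pd/Zn-catalysed Negishi coupling with iodide 15 proceeds with retention at both alkenes, so the (4E) trisubstituted alkene and the new sp2–sp2 bond are set in one flask.

Step 9
Reactants: 18 tert-butyl(dimethyl){[(4E,6E,8E)-4,9-dimethyl-11-(trimethylsilyl)undeca-4,6,8-trien-10-yn-1-yl]oxy}silane
Product: 19 tert-butyl{[(4E,6E,8E)-4,9-dimethylundeca-4,6,8-trien-10-yn-1-yl]oxy}dimethylsilane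
Conditions: K2CO3 (cat.), MeOH–THF, rt
Reagents that add atoms: none
Why: Protodesilylation of the alkynylsilane with K2CO3/MeOH is selective in the presence of the primary TBS ether.

Step 10
Reactants: 19 tert-butyl{[(4E,6E,8E)-4,9-dimethylundeca-4,6,8-trien-10-yn-1-yl]oxy}dimethylsilane
Product: 21 tert-butyl{[(4E,6E,8E,10E)-11-iodo-4,9-dimethylundeca-4,6,8,10-tetraen-1-yl]oxy}dimethylsilane, via alkenylzirconocene chloride 20 (not isolated)
Conditions: Cp2Zr(H)Cl, THF, rt, dark; then I2, THF, −78 → 0 °C; used without storage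
Reagents that add atoms: iodine, II
Why: Hydrozirconation with Schwartz's reagent adds Zr–H syn, with zirconium at the terminal carbon of the conjugated alkyne and much faster than at the internal alkenes, and iodinolysis of the C–Zr bond with retention should give the (10E)-iodide.

Step 11
Reactants: 9 {[(1R)-4-(buta-1,3-diyn-1-yl)-3,5,5-trimethylcyclohex-3-en-1-yl]oxy}(tert-butyl)dimethylsilane, 21 tert-butyl{[(4E,6E,8E,10E)-11-iodo-4,9-dimethylundeca-4,6,8,10-tetraen-1-yl]oxy}dimethylsilane
Product: 23 tert-butyl{[(4E,6E,8E,10E,12E)-15-[(4R)-4-{[tert-butyl(dimethyl)silyl]oxy}-2,6,6-trimethylcyclohex-1-en-1-yl]-4,9,13-trimethylpentadeca-4,6,8,10,12-pentaen-14-yn-1-yl]oxy}dimethylsilane, via enynylalane 22 (not isolated)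
Conditions: 9 (slight excess), Me3Al, Cp2ZrCl2 (cat.), CH2Cl2, 0 °C → rt; volatiles off; then 21, ZnCl2 (cat.), Pd2(dba)3/P(2-furyl)3 (cat.), THF, rt, dark
Reagents that add atoms: trimethylaluminium, C[Al](C)C
Why: Me3Al/Cp2ZrCl2 generates a Zr–Al methyl species that adds Me–metal syn across the terminal C12≡C13 alkyne of 9, with methyl on the internal carbon C13 and aluminium on C12, and the resulting E-alane 22 is passed via zinc to the alkenyl–Pd(II) iodide formed from 21, reductive elimination then making the C11–C12 bond with retention at both alkenes. The closest known reaction type is the Zr-catalysed methylalumination of terminal alkynes (conjugated enynes included) followed by Pd/Zn-catalysed Negishi alkenyl–alkenyl coupling, here run on a terminal buta-1,3-diyne. No ring is closed and no stereocentre is created; the step fixes the C12=C13 geometry as E through the syn addition and carries the 10E geometry of 21 through unchanged. The selectivities needed are terminal-versus-internal alkyne, methyl-to-C13 regiochemistry and alkenyl-versus-methyl transfer: the C14≡C15 alkyne is shielded by tetrasubstituted ring carbon C1' with its gem-dimethyl and methyl-bearing neighbours and internal alkynes carbometalate far more slowly, conjugation directs aluminium to the terminus, and excess Me3Al is stripped off before the preferentially transferring alkenyl group meets palladium. Both TBS ethers are inert to the alane, and room temperature in the dark should avoid E/Z drift of the polyene.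

Step 12
Reactants: 23 tert-butyl{[(4E,6E,8E,10E,12E)-15-[(4R)-4-{[tert-butyl(dimethyl)silyl]oxy}-2,6,6-trimethylcyclohex-1-en-1-yl]-4,9,13-trimethylpentadeca-4,6,8,10,12-pentaen-14-yn-1-yl]oxy}dimethylsilane
Product: 24 (4E,6E,8E,10E,12E)-15-[(4R)-4-hydroxy-2,6,6-trimethylcyclohex-1-en-1-yl]-4,9,13-trimethylpentadeca-4,6,8,10,12-pentaen-14-yn-1-ol (CNP0344116.1)
Conditions: TBAF, THF, 0 °C → rt, dark
Reagents that add atoms: none
Why: Fluoride-mediated desilylation cleaves both TBS ethers under non-acidic conditions that should leave the polyenyne geometry and the carbinol centre untouched.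

**Compound list**

1 | (4R,6R)-4-hydroxy-2,2,6-trimethylcyclohexan-1-one (actinol) | C[C@H]1C(=O)C(C)(C)C[C@H](O)C1 | starting material
2 | (4R,6R)-4-{[tert-butyl(dimethyl)silyl]oxy}-2,2,6-trimethylcyclohexan-1-one | C[C@H]1C(=O)C(C)(C)C[C@H](O[Si](C)(C)C(C)(C)C)C1 | intermediate
3 | lithium (4R)-4-{[tert-butyl(dimethyl)silyl]oxy}-2,6,6-trimethylcyclohex-1-en-1-olate (lithium enolate of 2, formed in the flask) | CC1=C(O[Li])C(C)(C)C[C@H](O[Si](C)(C)C(C)(C)C)C1 | intermediate
4 | (4R)-4-{[tert-butyl(dimethyl)silyl]oxy}-2,6,6-trimethylcyclohex-1-en-1-yl trifluoromethanesulfonate | CC1=C(OS(=O)(=O)C(F)(F)F)C(C)(C)C[C@H](O[Si](C)(C)C(C)(C)C)C1 | intermediate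
5 | 1,4-bis(trimethylsilyl)buta-1,3-diyne | C[Si](C)(C)C#CC#C[Si](C)(C)C | starting material
6 | [4-(trimethylsilyl)buta-1,3-diyn-1-yl]lithium (formed in the flask) | [Li]C#CC#C[Si](C)(C)C | intermediate
7 | chlorido[4-(trimethylsilyl)buta-1,3-diyn-1-yl]zinc (formed in the flask) | Cl[Zn]C#CC#C[Si](C)(C)C | intermediate
8 | tert-butyl(dimethyl)({(1R)-3,5,5-trimethyl-4-[4-(trimethylsilyl)buta-1,3-diyn-1-yl]cyclohex-3-en-1-yl}oxy)silane | CC1=C(C#CC#C[Si](C)(C)C)C(C)(C)C[C@H](O[Si](C)(C)C(C)(C)C)C1 | intermediate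
9 | {[(1R)-4-(buta-1,3-diyn-1-yl)-3,5,5-trimethylcyclohex-3-en-1-yl]oxy}(tert-butyl)dimethylsilane | CC1=C(C#CC#C)C(C)(C)C[C@H](O[Si](C)(C)C(C)(C)C)C1 | intermediate
10 | (2E)-3-methylpent-2-en-4-yn-1-ol | C#C/C(C)=C/CO | starting material
11 | dilithium salt of 10 (lithium alkoxide and lithium acetylide, formed in the flask) | [Li]C#C/C(C)=C/CO[Li] | intermediate
12 | trimethyl{[(2E)-3-methyl-5-(trimethylsilyl)pent-2-en-4-yn-1-yl]oxy}silane (formed in the flask) | C[Si](C)(C)C#C/C(C)=C/CO[Si](C)(C)C | intermediate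
13 | (2E)-3-methyl-5-(trimethylsilyl)pent-2-en-4-yn-1-ol | C[Si](C)(C)C#C/C(C)=C/CO | intermediate
14 | (2E)-3-methyl-5-(trimethylsilyl)pent-2-en-4-ynal | C[Si](C)(C)C#C/C(C)=C/C=O | intermediate
15 | [(3E,5E)-6-iodo-3-methylhexa-3,5-dien-1-yn-1-yl]trimethylsilane | C[Si](C)(C)C#C/C(C)=C/C=C/I | intermediate
16 | tert-butyl(dimethyl)(pent-4-yn-1-yloxy)silane | C#CCCCO[Si](C)(C)C(C)(C)C | starting material
17 | [(1E)-5-{[tert-butyl(dimethyl)silyl]oxy}-2-methylpent-1-en-1-yl]dimethylalumane (formed in the flask) | C[Al](C)/C=C(\C)CCCO[Si](C)(C)C(C)(C)C | intermediate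
18 | tert-butyl(dimethyl){[(4E,6E,8E)-4,9-dimethyl-11-(trimethylsilyl)undeca-4,6,8-trien-10-yn-1-yl]oxy}silane | C[Si](C)(C)C#C/C(C)=C/C=C/C=C(\C)CCCO[Si](C)(C)C(C)(C)C | intermediate
19 | tert-butyl{[(4E,6E,8E)-4,9-dimethylundeca-4,6,8-trien-10-yn-1-yl]oxy}dimethylsilane | C#C/C(C)=C/C=C/C=C(\C)CCCO[Si](C)(C)C(C)(C)C | intermediate
20 | chloridobis(cyclopentadienyl)[(1E,3E,5E,7E)-11-{[tert-butyl(dimethyl)silyl]oxy}-3,8-dimethylundeca-1,3,5,7-tetraen-1-yl]zirconium (formed in the flask; Cp drawn η1) | Cl[Zr](/C=C/C(C)=C/C=C/C=C(\C)CCCO[Si](C)(C)C(C)(C)C)(C1C=CC=C1)C1C=CC=C1 | intermediate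
21 | tert-butyl{[(4E,6E,8E,10E)-11-iodo-4,9-dimethylundeca-4,6,8,10-tetraen-1-yl]oxy}dimethylsilane | I/C=C/C(C)=C/C=C/C=C(\C)CCCO[Si](C)(C)C(C)(C)C | intermediate
22 | [(1E)-4-[(4R)-4-{[tert-butyl(dimethyl)silyl]oxy}-2,6,6-trimethylcyclohex-1-en-1-yl]-2-methylbut-1-en-3-yn-1-yl]dimethylalumane (formed in the flask) | CC1=C(C#C/C(C)=C/[Al](C)C)C(C)(C)C[C@H](O[Si](C)(C)C(C)(C)C)C1 | intermediate
23 | tert-butyl{[(4E,6E,8E,10E,12E)-15-[(4R)-4-{[tert-butyl(dimethyl)silyl]oxy}-2,6,6-trimethylcyclohex-1-en-1-yl]-4,9,13-trimethylpentadeca-4,6,8,10,12-pentaen-14-yn-1-yl]oxy}dimethylsilane (bis-TBS ether of 24) | CC1=C(C#C/C(C)=C/C=C/C(C)=C/C=C/C=C(\C)CCCO[Si](C)(C)C(C)(C)C)C(C)(C)C[C@H](O[Si](C)(C)C(C)(C)C)C1 | intermediate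
24 | (4E,6E,8E,10E,12E)-15-[(4R)-4-hydroxy-2,6,6-trimethylcyclohex-1-en-1-yl]-4,9,13-trimethylpentadeca-4,6,8,10,12-pentaen-14-yn-1-ol | CC1=C(C#C/C(C)=C/C=C/C(C)=C/C=C/C=C(\C)CCCO)C(C)(C)C[C@H](O)C1 | target

**Summary**

Total step count: 12. Longest linear sequence: 8 steps (10 → 24, steps 5–12); the ring branch from 1 is 6 steps.

**Steps most likely to fail**

Step 11. The acidic terminal C–H of the diyne may be metalated instead of carbometalated, methyl addition may be unselective or run on to the internal alkyne, or the sensitive iodide 21 may decay before it couples. The fallback builds the C11–C12 bond on a four-carbon unit and attaches the ring last; it sets out from 19 (and 4) and comes back at 23. Propargyl alcohol is methylaluminated (Me3Al, cat. Cp2ZrCl2) and iodinated to (2E)-3-iodo-2-methylprop-2-en-1-ol F1. Trienyne 19 is hydrozirconated to 20 as in step 10 and, without iodinolysis, cross-coupled (ZnCl2, Pd catalyst) with F1 used as its magnesium alkoxide, giving (2E,4E,6E,8E,10E)-14-{[tert-butyl(dimethyl)silyl]oxy}-2,6,11-trimethyltetradeca-2,4,6,8,10-pentaen-1-ol F2. MnO2 oxidation gives the corresponding pentaenal F3, and Colvin homologation (lithiated trimethylsilyldiazomethane, THF, −78 °C) gives the terminal pentaenyne tert-butyl{[(4E,6E,8E,10E,12E)-4,9,13-trimethylpentadeca-4,6,8,10,12-pentaen-14-yn-1-yl]oxy}dimethylsilane F4. Sonogashira coupling of F4 with triflate 4 (Pd(PPh3)4, CuI, i-Pr2NH) then gives 23.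

Step 10. Iodine may scramble E/Z geometry or degrade the tetraene during iodinolysis of 20, Schwartz's reagent may over-reduce, and 21 may be lost on isolation. The fallback reverses the polarity so that the halogen sits on the robust enyne; it sets out from 9 and 19 and comes back at 23. Diyne 9 is methylaluminated as in step 11 and alane 22 is quenched with I2 to give tert-butyl({(1R)-4-[(3E)-4-iodo-3-methylbut-3-en-1-yn-1-yl]-3,5,5-trimethylcyclohex-3-en-1-yl}oxy)dimethylsilane F5. Trienyne 19 is hydrozirconated to 20 and coupled in the same flask with F5 (ZnCl2, Pd2(dba)3/P(2-furyl)3), giving 23 without the tetraenyl iodide being made.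

Step 3. Oxidative addition into the tetrasubstituted, neopentyl-flanked triflate may be slow, so that homocoupling or decay of zinc diynide 7 dominates. The fallback replaces cross-coupling by carbonyl addition and dehydration; it sets out from 2 and comes back at 8. Lithium diynide 6 (from 5 as in step 3, with CeCl3 if enolisation competes) is added to ketone 2 to give (4R,6R)-4-{[tert-butyl(dimethyl)silyl]oxy}-2,2,6-trimethyl-1-[4-(trimethylsilyl)buta-1,3-diyn-1-yl]cyclohexan-1-ol F6 as a mixture of C-1 epimers. Dehydration with SOCl2/pyridine can eliminate only toward the C-6 methine, because the other neighbour is quaternary, and gives 8.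

**Further compounds**

F1 | step 11 | (2E)-3-iodo-2-methylprop-2-en-1-ol | OC/C(C)=C/I
F2 | step 11 | (2E,4E,6E,8E,10E)-14-{[tert-butyl(dimethyl)silyl]oxy}-2,6,11-trimethyltetradeca-2,4,6,8,10-pentaen-1-ol | OC/C(C)=C/C=C/C(C)=C/C=C/C=C(\C)CCCO[Si](C)(C)C(C)(C)C
F3 | step 11 | (2E,4E,6E,8E,10E)-14-{[tert-butyl(dimethyl)silyl]oxy}-2,6,11-trimethyltetradeca-2,4,6,8,10-pentaenal | O=C/C(C)=C/C=C/C(C)=C/C=C/C=C(\C)CCCO[Si](C)(C)C(C)(C)C
F4 | step 11 | tert-butyl{[(4E,6E,8E,10E,12E)-4,9,13-trimethylpentadeca-4,6,8,10,12-pentaen-14-yn-1-yl]oxy}dimethylsilane | C#C/C(C)=C/C=C/C(C)=C/C=C/C=C(\C)CCCO[Si](C)(C)C(C)(C)C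
F5 | step 10 | tert-butyl({(1R)-4-[(3E)-4-iodo-3-methylbut-3-en-1-yn-1-yl]-3,5,5-trimethylcyclohex-3-en-1-yl}oxy)dimethylsilane | CC1=C(C#C/C(C)=C/I)C(C)(C)C[C@H](O[Si](C)(C)C(C)(C)C)C1
F6 | step 3 | (4R,6R)-4-{[tert-butyl(dimethyl)silyl]oxy}-2,2,6-trimethyl-1-[4-(trimethylsilyl)buta-1,3-diyn-1-yl]cyclohexan-1-ol (C-1 epimer mixture) | C[C@H]1C(O)(C#CC#C[Si](C)(C)C)C(C)(C)C[C@H](O[Si](C)(C)C(C)(C)C)C1
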